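**Strategy**

Everything rests on disconnecting O1–C2 of the dihydrobenzofuran. Because C2 carries the 4-hydroxy-3-methoxyphenyl ring, a hydroxyl on C2 leaves under mild acid and a para-quinone methide results, whatever the C2 configuration was; the C7a phenol then closes the furan ring 5-exo and places that aryl group trans to C9 on C3. One operation thus makes the ring, the O1–C2 bond and the C2 stereocentre. The precursor is an open-chain 1,2-diarylpropane-1,3-diol with both phenols free, C3 set as S by an Evans aldol reaction, and the propanol carried as a TBDPS ether instead of TBS, so that the only marker distinguishing the two primary alcohols survives the acid.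

Key step: step 12

Assumption: atom labels follow the dihydrobenzofuran (O1, C2, C3, C3a, C7a; C9 is the CH2O carbon on C3) and the target is taken as trans-(2R,3S), as its SMILES encodes; compounds 15–18 are written as the expected syn aldol isomer, and any C2 epimer travels with them because step 12 erases that centre.

Abbreviations: TBS = tert-butyldimethylsilyl; TBDPS = tert-butyldiphenylsilyl.

**Route**

Step 1
Reactants: 1 ferulic acid
Product: 2 dihydroferulic acid [3-(4-hydroxy-3-methoxyphenyl)propanoic acid]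
Conditions: H2 (1 atm), 10% Pd/C, MeOH, rt
Reagents that add atoms: none
Why: Catalytic hydrogenation over Pd/C saturates the cinnamic C=C quickly and leaves the arene, the phenol and the acid untouched.

Step 2
Reactants: 2 dihydroferulic acid
Product: 3 3-(3-bromo-4-hydroxy-5-methoxyphenyl)propanoic acid
Conditions: Br2 (1.0 equiv), AcOH, rt
Reagents that add atoms: bromine, BrBr
Why: Electrophilic aromatic bromination should be directed by the free hydroxyl, the strongest donor, to its only open ortho position (C5), as is usual for 4-substituted guaiacols.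

Step 3
Reactants: 3 3-(3-bromo-4-hydroxy-5-methoxyphenyl)propanoic acid
Product: 4 2-bromo-4-(3-hydroxypropyl)-6-methoxyphenol
Conditions: BH3·THF (3 equiv), THF, 0 °C → rt; then H2O, aq. HCl
Reagents that add atoms: none
Why: Borane reduces the carboxylic acid to the primary alcohol through an acyloxyborane and does not touch the aryl bromide (chemoselective borane reduction).

Step 4
Reactants: 4 2-bromo-4-(3-hydroxypropyl)-6-methoxyphenol
Product: 6 {2-bromo-4-[3-(tert-butyldiphenylsilyloxy)propyl]-6-methoxyphenoxy}(tert-butyl)dimethylsilane, via mono-TBDPS ether 5 (not isolated)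
Conditions: TBDPSCl (1.05 equiv), imidazole (4 equiv), CH2Cl2–DMF, 0 °C; then TBSCl (1.5 equiv), rt → 40 °C
Reagents that add atoms: tert-butyl(chloro)diphenylsilane, CC(C)(C)[Si](Cl)(c1ccccc1)c1ccccc1; tert-butyl(chloro)dimethylsilane, CC(C)(C)[Si](C)(C)Cl
Why: Sequential silyl ether formation in one flask: the bulky TBDPS chloride should silylate the unhindered primary alcohol well before the di-ortho-substituted phenol, which the smaller TBS chloride then caps.

Step 5
Reactants: 6 {2-bromo-4-[3-(tert-butyldiphenylsilyloxy)propyl]-6-methoxyphenoxy}(tert-butyl)dimethylsilane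
Product: 7 tert-butyl 2-{2-(TBS-oxy)-3-methoxy-5-[3-(TBDPS-oxy)propyl]phenyl}acetate
Conditions: ClZnCH2CO2t-Bu (1.5 equiv, 0.5 M in Et2O), Pd(dba)2 (2 mol%), Q-Phos (2 mol%), THF, rt → 50 °C
Reagents that add atoms: (2-tert-butoxy-2-oxoethyl)zinc chloride, CC(C)(C)OC(=O)C[Zn]Cl
Why: Palladium-catalysed α-arylation of a Reformatsky-type zinc ester enolate (Negishi-type coupling) is neutral enough for both silyl ethers, and the bulky electron-rich ferrocenylphosphine should carry the ortho-substituted, electron-rich bromide through oxidative addition and reductive elimination.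

Step 6
Reactants: 7 tert-butyl 2-{2-(TBS-oxy)-3-methoxy-5-[3-(TBDPS-oxy)propyl]phenyl}acetate
Product: 8 2-{2-(TBS-oxy)-3-methoxy-5-[3-(TBDPS-oxy)propyl]phenyl}acetic acid
Conditions: TFA–CH2Cl2 (1:4), 0 °C, short contact time
Reagents that add atoms: none
Why: Acidolysis of the tert-butyl ester through the tert-butyl cation is much faster than protonolysis of an aryl TBS or a primary TBDPS ether, and both free ring positions are flanked on both sides, which should suppress tert-butylation.

Step 7
Reactants: 8 2-{2-(TBS-oxy)-3-methoxy-5-[3-(TBDPS-oxy)propyl]phenyl}acetic acid; 9 (R)-4-benzyl-2-oxazolidinone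
Product: 11 (R)-4-benzyl-3-(2-{2-(TBS-oxy)-3-methoxy-5-[3-(TBDPS-oxy)propyl]phenyl}acetyl)oxazolidin-2-one, via mixed pivalic anhydride 10 (not isolated)
Conditions: PivCl, Et3N, THF, −20 °C; then LiCl, 9, −20 °C → rt
Reagents that add atoms: none
Why: N-Acylation of the oxazolidinone through the pivalic mixed anhydride with LiCl/Et3N activation, in which the nucleophile attacks the unhindered arylacetyl carbonyl and not the pivaloyl one.

Step 8
Reactants: 12 vanillin
Product: 13 4-(tert-butyldimethylsilyloxy)-3-methoxybenzaldehyde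
Conditions: TBSCl, imidazole, CH2Cl2, rt
Reagents that add atoms: tert-butyl(chloro)dimethylsilane, CC(C)(C)[Si](C)(C)Cl
Why: Standard silyl ether formation masks the acidic phenol for the boron aldol reaction.

Step 9
Reactants: 11 (R)-4-benzyl-3-(2-{2-(TBS-oxy)-3-methoxy-5-[3-(TBDPS-oxy)propyl]phenyl}acetyl)oxazolidin-2-one; 13 4-(tert-butyldimethylsilyloxy)-3-methoxybenzaldehyde
Product: 16 (R)-4-benzyl-3-[(2R,3R)-2-{2-(TBS-oxy)-3-methoxy-5-[3-(TBDPS-oxy)propyl]phenyl}-3-hydroxy-3-(4-TBS-oxy-3-methoxyphenyl)propanoyl]oxazolidin-2-one, via Z boron enolate 14 (not isolated), via boron aldolate 15 (not isolated)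
Conditions: Bu2BOTf (1.2 equiv), i-Pr2NEt (1.4 equiv), CH2Cl2, 0 °C; then 13, −78 → 0 °C; then pH 7 buffer, MeOH, 30% H2O2, 0 °C
Reagents that add atoms: none
Why: Evans syn aldol reaction: soft enolisation gives the Z boron enolate, which adds to the aldehyde through a chair Zimmerman–Traxler transition state on the enolate face away from the benzyl group of the (R)-auxiliary, so the aryl-bearing α-carbon (future C3) is set R in the imide and the carbinol carbon R (syn), of which only the former has to be controlled.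

Step 10
Reactants: 16 (R)-4-benzyl-3-[(2R,3R)-2-{2-(TBS-oxy)-3-methoxy-5-[3-(TBDPS-oxy)propyl]phenyl}-3-hydroxy-3-(4-TBS-oxy-3-methoxyphenyl)propanoyl]oxazolidin-2-one
Product: 17 (1R,2S)-2-{2-(TBS-oxy)-3-methoxy-5-[3-(TBDPS-oxy)propyl]phenyl}-1-(4-TBS-oxy-3-methoxyphenyl)propane-1,3-diol
Conditions: NaBH4 (4 equiv), THF–H2O (4:1), 0 °C → rt
Reagents that add atoms: none
Why: Reductive cleavage of the N-acyloxazolidinone: borohydride attacks the exocyclic imide carbonyl, the auxiliary is expelled and the aldehyde is reduced on without deprotonation of the α-carbon, whose descriptor becomes S only because CH2OH now ranks below the carbinol carbon.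

Step 11
Reactants: 17 (1R,2S)-2-{2-(TBS-oxy)-3-methoxy-5-[3-(TBDPS-oxy)propyl]phenyl}-1-(4-TBS-oxy-3-methoxyphenyl)propane-1,3-diol
Product: 18 (1R,2S)-1-(4-hydroxy-3-methoxyphenyl)-2-{2-hydroxy-3-methoxy-5-[3-(TBDPS-oxy)propyl]phenyl}propane-1,3-diol
Conditions: K2CO3 (3 equiv), MeOH, rt, Ar; then aq. NH4Cl
Reagents that add atoms: none
Why: Carbonate-promoted methanolysis removes aryl silyl ethers because phenoxide is a good leaving group on silicon, whereas the alkyl TBDPS ether and the diol are inert (chemoselective desilylation).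

Step 12
Reactants: 18 (1R,2S)-1-(4-hydroxy-3-methoxyphenyl)-2-{2-hydroxy-3-methoxy-5-[3-(TBDPS-oxy)propyl]phenyl}propane-1,3-diol
Product: 20 [(2R,3S)-2-(4-hydroxy-3-methoxyphenyl)-7-methoxy-5-[3-(TBDPS-oxy)propyl]-2,3-dihydro-1-benzofuran-3-yl]methanol, via para-quinone methide 19 (not isolated)
Conditions: CSA (20 mol%), CH2Cl2–MeCN (4:1, 0.02 M), 0 °C → rt
Reagents that add atoms: none
Why: Protonation of the C2 hydroxyl and loss of water, pushed by the para-hydroxyl group, should give the planar para-quinone methide 19 from either C2 epimer, and the C7a phenol then adds to the exocyclic methide carbon with rearomatisation, forming O1–C2. This is the known acid-promoted cyclisation of 1-(4-hydroxyaryl)-2-(2-hydroxyaryl)propane-1,3-diols to trans-2-aryl-2,3-dihydrobenzofurans (quinone methide formation followed by intramolecular oxa-1,6-addition). The five-membered ring closes 5-exo-trig, since the attacked C=C stays outside the new ring. C2 is controlled by C3 alone: allylic 1,3-strain holds the C3–H in the plane of the methide, so oxygen is delivered on the face that leaves the guaiacyl group anti to C9, and since the C2–O1 bond can re-ionise under the same acid, any cis isomer should drain to the more stable trans-(2R,3S) product. The step needs this diastereoselectivity at C2, chemoselectivity for the phenol over the C9 hydroxyl, secured because the latter could only form an oxetane, and ring closure faster than proton loss from C3, secured by the intramolecular five-membered closure in a dilute, non-nucleophilic medium. C3 never becomes part of the ionising system, and the TBDPS ether should tolerate the catalytic sulfonic acid.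

Step 13
Reactants: 20 [(2R,3S)-2-(4-hydroxy-3-methoxyphenyl)-7-methoxy-5-[3-(TBDPS-oxy)propyl]-2,3-dihydro-1-benzofuran-3-yl]methanol; 21 p-coumaric acid
Product: 22 [(2R,3S)-2-(4-hydroxy-3-methoxyphenyl)-7-methoxy-5-[3-(TBDPS-oxy)propyl]-2,3-dihydro-1-benzofuran-3-yl]methyl (E)-3-(4-hydroxyphenyl)prop-2-enoate
Conditions: 21 (1.2 equiv), PPh3 (1.3 equiv), DIAD (1.3 equiv), THF, 0 °C → rt
Reagents that add atoms: none
Why: Mitsunobu esterification activates the primary C9 alcohol as its oxyphosphonium salt, and only the carboxylic acid is acidic enough to protonate the betaine and serve as nucleophile, so the phenols should stay free and no stereocentre is involved.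

Step 14
Reactants: 22 [(2R,3S)-2-(4-hydroxy-3-methoxyphenyl)-7-methoxy-5-[3-(TBDPS-oxy)propyl]-2,3-dihydro-1-benzofuran-3-yl]methyl (E)-3-(4-hydroxyphenyl)prop-2-enoate
Product: 23 [(2R,3S)-2-(4-hydroxy-3-methoxyphenyl)-5-(3-hydroxypropyl)-7-methoxy-2,3-dihydro-1-benzofuran-3-yl]methyl (E)-3-(4-hydroxyphenyl)prop-2-enoate
Conditions: HF·pyridine, pyridine, THF, 0 °C → rt
Reagents that add atoms: none
Why: Fluoride cleavage of the silyl ether is driven by the Si–F bond, and buffered HF·pyridine is neither basic enough to open the dihydrobenzofuran through its phenoxide nor nucleophilic towards the cinnamate ester.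

Step 15
Reactants: 23 [(2R,3S)-2-(4-hydroxy-3-methoxyphenyl)-5-(3-hydroxypropyl)-7-methoxy-2,3-dihydro-1-benzofuran-3-yl]methyl (E)-3-(4-hydroxyphenyl)prop-2-enoate; 1 ferulic acid
Product: 24 (+)-boehmenan X
Conditions: 1 (1.2 equiv), PPh3 (1.3 equiv), DIAD (1.3 equiv), THF, 0 °C → rt
Reagents that add atoms: none
Why: A second chemoselective Mitsunobu esterification, now at the liberated primary propanol, in which the carboxylate of ferulic acid should again outcompete the phenols as nucleophile.

**Compound list**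

1 | ferulic acid [(E)-3-(4-hydroxy-3-methoxyphenyl)prop-2-enoic acid] | COc1cc(/C=C/C(=O)O)ccc1O | starting material
2 | dihydroferulic acid [3-(4-hydroxy-3-methoxyphenyl)propanoic acid] | COc1cc(CCC(=O)O)ccc1O | intermediate
3 | 3-(3-bromo-4-hydroxy-5-methoxyphenyl)propanoic acid | COc1cc(CCC(=O)O)cc(Br)c1O | intermediate
4 | 2-bromo-4-(3-hydroxypropyl)-6-methoxyphenol | COc1cc(CCCO)cc(Br)c1O | intermediate
5 | 2-bromo-4-[3-(tert-butyldiphenylsilyloxy)propyl]-6-methoxyphenol (mono-TBDPS ether) | COc1cc(CCCO[Si](c2ccccc2)(c2ccccc2)C(C)(C)C)cc(Br)c1O | intermediate (not isolated)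
6 | {2-bromo-4-[3-(tert-butyldiphenylsilyloxy)propyl]-6-methoxyphenoxy}(tert-butyl)dimethylsilane | COc1cc(CCCO[Si](c2ccccc2)(c2ccccc2)C(C)(C)C)cc(Br)c1O[Si](C)(C)C(C)(C)C | intermediate
7 | tert-butyl 2-{2-(TBS-oxy)-3-methoxy-5-[3-(TBDPS-oxy)propyl]phenyl}acetate | COc1cc(CCCO[Si](c2ccccc2)(c2ccccc2)C(C)(C)C)cc(CC(=O)OC(C)(C)C)c1O[Si](C)(C)C(C)(C)C | intermediate
8 | 2-{2-(TBS-oxy)-3-methoxy-5-[3-(TBDPS-oxy)propyl]phenyl}acetic acid | COc1cc(CCCO[Si](c2ccccc2)(c2ccccc2)C(C)(C)C)cc(CC(=O)O)c1O[Si](C)(C)C(C)(C)C | intermediate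
9 | (R)-4-benzyl-2-oxazolidinone | O=C1N[C@H](Cc2ccccc2)CO1 | starting material
10 | mixed anhydride of 8 with pivalic acid | COc1cc(CCCO[Si](c2ccccc2)(c2ccccc2)C(C)(C)C)cc(CC(=O)OC(=O)C(C)(C)C)c1O[Si](C)(C)C(C)(C)C | intermediate (not isolated)
11 | (R)-4-benzyl-3-(2-{2-(TBS-oxy)-3-methoxy-5-[3-(TBDPS-oxy)propyl]phenyl}acetyl)oxazolidin-2-one | COc1cc(CCCO[Si](c2ccccc2)(c2ccccc2)C(C)(C)C)cc(CC(=O)N2[C@H](Cc3ccccc3)COC2=O)c1O[Si](C)(C)C(C)(C)C | intermediate
12 | vanillin | COc1cc(C=O)ccc1O | starting material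
13 | 4-(tert-butyldimethylsilyloxy)-3-methoxybenzaldehyde | COc1cc(C=O)ccc1O[Si](C)(C)C(C)(C)C | intermediate
14 | Z dibutylboron enolate of 11 (aryl cis to O–B) | COc1cc(CCCO[Si](c2ccccc2)(c2ccccc2)C(C)(C)C)cc(/C=C(\OB(CCCC)CCCC)N2[C@H](Cc3ccccc3)COC2=O)c1O[Si](C)(C)C(C)(C)C | intermediate (not isolated)
15 | dibutylboron aldolate of 16 [(2R,3R)] | COc1cc(CCCO[Si](c2ccccc2)(c2ccccc2)C(C)(C)C)cc([C@@H](C(=O)N2[C@H](Cc3ccccc3)COC2=O)[C@@H](OB(CCCC)CCCC)c2ccc(O[Si](C)(C)C(C)(C)C)c(OC)c2)c1O[Si](C)(C)C(C)(C)C | intermediate (not isolated)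
16 | (R)-4-benzyl-3-[(2R,3R)-2-{2-(TBS-oxy)-3-methoxy-5-[3-(TBDPS-oxy)propyl]phenyl}-3-hydroxy-3-(4-TBS-oxy-3-methoxyphenyl)propanoyl]oxazolidin-2-one | COc1cc(CCCO[Si](c2ccccc2)(c2ccccc2)C(C)(C)C)cc([C@@H](C(=O)N2[C@H](Cc3ccccc3)COC2=O)[C@@H](O)c2ccc(O[Si](C)(C)C(C)(C)C)c(OC)c2)c1O[Si](C)(C)C(C)(C)C | intermediate
17 | (1R,2S)-2-{2-(TBS-oxy)-3-methoxy-5-[3-(TBDPS-oxy)propyl]phenyl}-1-(4-TBS-oxy-3-methoxyphenyl)propane-1,3-diol | COc1cc(CCCO[Si](c2ccccc2)(c2ccccc2)C(C)(C)C)cc([C@@H](CO)[C@@H](O)c2ccc(O[Si](C)(C)C(C)(C)C)c(OC)c2)c1O[Si](C)(C)C(C)(C)C | intermediate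
18 | (1R,2S)-1-(4-hydroxy-3-methoxyphenyl)-2-{2-hydroxy-3-methoxy-5-[3-(TBDPS-oxy)propyl]phenyl}propane-1,3-diol (key-step precursor; a 1S epimer would react alike) | COc1cc(CCCO[Si](c2ccccc2)(c2ccccc2)C(C)(C)C)cc([C@@H](CO)[C@@H](O)c2ccc(O)c(OC)c2)c1O | intermediate
19 | para-quinone methide from 18 (C3 intact, C2 trigonal) | COc1cc(CCCO[Si](c2ccccc2)(c2ccccc2)C(C)(C)C)cc([C@@H](CO)C=C2C=CC(=O)C(OC)=C2)c1O | intermediate (not isolated)
20 | [(2R,3S)-2-(4-hydroxy-3-methoxyphenyl)-7-methoxy-5-[3-(TBDPS-oxy)propyl]-2,3-dihydro-1-benzofuran-3-yl]methanol (trans) | CC(C)(C)[Si](c1ccccc1)(c1ccccc1)OCCCc1cc(OC)c2c(c1)[C@@H](CO)[C@H](c1ccc(O)c(OC)c1)O2 | intermediate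
21 | p-coumaric acid | O=C(O)/C=C/c1ccc(O)cc1 | starting material
22 | C9 (E)-p-coumarate of 20 | CC(C)(C)[Si](c1ccccc1)(c1ccccc1)OCCCc1cc(OC)c2c(c1)[C@@H](COC(=O)/C=C/c1ccc(O)cc1)[C@H](c1ccc(O)c(OC)c1)O2 | intermediate
23 | [(2R,3S)-2-(4-hydroxy-3-methoxyphenyl)-5-(3-hydroxypropyl)-7-methoxy-2,3-dihydro-1-benzofuran-3-yl]methyl (E)-3-(4-hydroxyphenyl)prop-2-enoate | OCCCc1cc(OC)c2c(c1)[C@@H](COC(=O)/C=C/c1ccc(O)cc1)[C@H](c1ccc(O)c(OC)c1)O2 | intermediate
24 | (+)-boehmenan X [(2R,3S); C9 p-coumarate, propyl ferulate] | COc1cc(/C=C/C(=O)OCCCc2cc(OC)c3c(c2)[C@@H](COC(=O)/C=C/c2ccc(O)cc2)[C@H](c2ccc(O)c(OC)c2)O3)ccc1O | target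

**Step count and risks**

Total: 15 steps. Longest linear sequence: 14 steps (1–7, then 9–15); step 8 is a one-step side branch.

Steps most likely to fail:

1. Step 12 (key step). Ring closure may be outrun by proton loss from C3 of the methide, which would erase the C3 centre, or by intermolecular capture, or the cis-to-trans equilibration may stall. The fallback releases the methide by base instead of acid. From 17, acetylation (Ac2O, pyridine, DMAP, CH2Cl2) would give the diacetate F1. TBAF in THF at 0 °C would remove the two aryl silyl groups, and the para-phenoxide would expel the benzylic acetate in a 1,6-elimination to give the quinone methide acetate F2. The neighbouring phenoxide would close this to the trans-dihydrobenzofuran C9 acetate F3, and K2CO3 in MeOH would cleave the acetate and rejoin the route at 20.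

2. Step 5. Oxidative addition and transmetalation at the bromide next to the bulky silyloxy group may be slow, so that protodebromination or decay of the zinc enolate takes over. The fallback uses an allyl group as a masked acetic acid. From 6, Stille coupling with allyltributylstannane (Pd(PPh3)4, toluene, 100 °C) would give the allylarene F4. Lemieux–Johnson cleavage (cat. OsO4, NaIO4, 2,6-lutidine, dioxane–H2O) would give the arylacetaldehyde F5, and Pinnick oxidation (NaClO2, NaH2PO4, 2-methyl-2-butene, t-BuOH–H2O) would rejoin the route at 8, bypassing step 6 as well.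

3. Step 13 (step 15 runs the same reaction type with one more phenol present). Activating the alcohol in the presence of free phenols may lose chemoselectivity, through phenol O-alkylation or elimination across C3–C9. The fallback activates the acid instead and then unmasks. From 20, Steglich acylation with commercial (E)-4-acetoxycinnamic acid (2.5 equiv, EDC·HCl, DMAP, CH2Cl2) would esterify both the C9 hydroxyl and the guaiacyl phenol to give the bis-ester F6. Pyrrolidine in CH2Cl2 at 0 °C would then cleave the aryl esters (two acetates and the aryl cinnamate) much faster than the alkyl cinnamate and rejoin the route at 22.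

**Further compounds**

F1 | step 12 | diacetate of 17 (C9 and C2 acetates, silyl groups retained) | COc1cc(CCCO[Si](c2ccccc2)(c2ccccc2)C(C)(C)C)cc([C@@H](COC(C)=O)[C@@H](OC(C)=O)c2ccc(O[Si](C)(C)C(C)(C)C)c(OC)c2)c1O[Si](C)(C)C(C)(C)C
F2 | step 12 | para-quinone methide bearing the C9 acetate | COc1cc(CCCO[Si](c2ccccc2)(c2ccccc2)C(C)(C)C)cc([C@@H](COC(C)=O)C=C2C=CC(=O)C(OC)=C2)c1O
F3 | step 12 | C9 acetate of 20 [(2R,3S), trans] | CC(C)(C)[Si](c1ccccc1)(c1ccccc1)OCCCc1cc(OC)c2c(c1)[C@@H](COC(C)=O)[C@H](c1ccc(O)c(OC)c1)O2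
F4 | step 5 | {2-allyl-4-[3-(tert-butyldiphenylsilyloxy)propyl]-6-methoxyphenoxy}(tert-butyl)dimethylsilane | COc1cc(CCCO[Si](c2ccccc2)(c2ccccc2)C(C)(C)C)cc(CC=C)c1O[Si](C)(C)C(C)(C)C
F5 | step 5 | 2-{2-(TBS-oxy)-3-methoxy-5-[3-(TBDPS-oxy)propyl]phenyl}acetaldehyde | COc1cc(CCCO[Si](c2ccccc2)(c2ccccc2)C(C)(C)C)cc(CC=O)c1O[Si](C)(C)C(C)(C)C
F6 | step 13 | bis[(E)-4-acetoxycinnamoyl] derivative of 20 (C9 ester and guaiacyl aryl ester) | CC(C)(C)[Si](c1ccccc1)(c1ccccc1)OCCCc1cc(OC)c2c(c1)[C@@H](COC(=O)/C=C/c1ccc(OC(C)=O)cc1)[C@H](c1ccc(OC(=O)/C=C/c3ccc(OC(C)=O)cc3)c(OC)c1)O2
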